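(The constants belong to no real substance; the result is computed.)

In flask ash, J takes D at 0.0600 min⁻¹ at the start, slower than X and E together take it, at 0.253 min⁻¹. This comparison carries the reckoning.

| flask | J | Q | temperature | time |
|---|---|---|---|---|
| ash | 2.0 M | 2.00 M | 40 °C | 2.5 h |
| larch | 2.0 M | 2.00 M | 10 °C | 2.5 h |
| alder | 2.0 M | 2.00 M | 25 °C | 2.5 h |

    J + D → J.D (k1 = 0.030 L mol⁻¹ min⁻¹, Ea1 = 66.0 kJ mol⁻¹)
    J + Q → D + L (k2 = 0.059 L mol⁻¹ min⁻¹, Ea2 = 72.0 kJ mol⁻¹)
    D ⇌ X (K3 = 15, k3 = 0.16 min⁻¹, Ea3 = 85.0 kJ mol⁻¹, ΔH3 = −27.0 kJ mol⁻¹)
    D ⇌ E (K4 = 3.0, k4 = 0.093 min⁻¹, Ea4 = 88.0 kJ mol⁻¹, ΔH4 = −18.0 kJ mol⁻¹)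
    (constants at 40 °C)

- in percentages every species weighs as the J in it: one J.D counts as two
- the constants hold at 40 °C; other temperatures follow from the activation energies and enthalpies

1. the best flask by share of X in all that became X or E or J.D; "all alike" if 1.5 percentage points covers them all (ash / larch / alder / all alike)
2. share of X in all that became X or E or J.D, ash
3. share of X in all that became X or E or J.D, larch
4. share of X in all that became X or E or J.D, alder

The capture share is the part of the D leaving forward that J takes: the capture constant times [J], over that product plus the forward constants of D to X and D to E. At the charge of ash it is 19.2 %. But the clock of J + Q, 8.47 min, is short against 2.5 h, and that step alone leaves about 5.35 % of J. So [J] goes back in at its mean, half the charge, and the share becomes 10.6 %.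

Now the ledger of ash. J is the limiting reagent: the charges are equal, and J pays in two steps while Q pays in one. Through J + Q pass 1.81 M, and the rest of the charge, 0.192 M, is captured, so J.D holds 19.2 % of the J. The free remainder, 80.8 %, sits in D, X and E. E returns to X through D with a half-life of 29.5 min, short against 2.5 h, so the remainder is reckoned as divided by the equilibrium constants at the asked time: X 63.8 %, E 12.8 %, D 4.25 %. The books close, and the share of X in ash is 66.6 %.

Larch and alder are reckoned from flows, each constant taken at the flask's own temperature. D goes forward to X and E at 0.00503 min⁻¹ and 0.00259 min⁻¹ in larch, and at 0.0310 min⁻¹ and 0.0170 min⁻¹ in alder. J + Q alone sets the mean [J] between the charge and what remains: 1.51 M in larch, 1.19 M in alder. Capture, counted double because one J.D weighs as two, then flows at 0.00619 min⁻¹ in larch and 0.0199 min⁻¹ in alder. The return of E has a half-life of 37.0 h in larch and 3.83 h in alder, longer than 2.5 h. So X's part of the X and E pool is carried from its forward value toward its equilibrium value by that half-life over the whole time, which gives 67.0 % in larch and 72.2 % in alder. That part, times the pool's part of the flows, gives 37.0 % for larch and 51.1 % for alder, and the best flask is ash.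

The forecast names ash, with 69 % for ash (65 % to 73 %), 39 % for larch (35 % to 43 %) and 52 % for alder (47 % to 57 %). These differ from the ledger's figures. Its ground: “Warmth favours X because D is drained faster by the high-activation first-order steps than it is captured by J”.

The flasks give 64.4 % in ash, 39.4 % in larch and 52.3 % in alder, so ash leads, as the forecast said, within its tolerance. The ash answer has moved by 5 points once J reaches 2.33 M or Q falls to 1.64 M. Flask ash read at 40 min still holds 12.6 % of its J. Its mean [J] is 1.13 M, so the capture share is 11.8 %. The ledger then passes 1.56 M through J + Q and puts 18.4 % of the J in J.D. That flask reads 1.57 M of L and 17.5 % in J.D.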